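all flasks: substrate 10 mM; initiator 0.50 mM

|  | coupling partner | temperature | remark | time |
|---|---|---|---|---|
| autumn | 40 mM (in portions, 3) | 2 °C | run made earlier; portions every 15 s |  |
| dusk | 80 mM (in portions, 3) | 19 °C | run made earlier; portions every 15 s |  |
| eta | 60.0 mM | −5 °C | everything together at the start | 20 min |
| beta | 30.0 mM (in portions, 3) | 25 °C | the portions of coupling partner follow each other after 15 s, the first at the start | 20 min |

- autumn (time / min: target / %): 4.00: 67.7; 12.0: 97.0; 20.0: 97.8; 30.0: 97.3
- dusk (time / min: target / %): 1.33: 86.2; 4.00: 97.5; 6.00: 97.4; 10.0: 97.2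

(standard deviation of a reading: 0.3 percentage points)



- the winner by amount of target, in percent of the substrate charged; "neither" if no more than 2 percentage points parts them (eta / beta / neither)
- how much target is there at the end, in percent of the substrate charged: eta
- how much target is there at the end, in percent of the substrate charged: beta

1. In the autumn and dusk runs target stops rising, so replace each flat stretch by its mean. The plateau shortfall, the share of the charge that is not target once the curve is flat, is 2.56% over those 5 readings. Its error of about 0.13 percentage points shifts eta and beta alike in this reckoning, so it doesn't part them.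

2. Reckon the end target as (1 − shortfall) × (1 − exp(−t/τ)), with τ a pseudo-first-order lifetime. The earliest readings give τ = 3.37 min for autumn and 0.616 min for dusk.

3. Beta's τ needn't be known well. Scaling dusk's by coupling partner alone gives 1.64 min, and 20 min is 12.2 lifetimes, so beta reckons at 97.4%.

4. Eta's τ must be known well. Extrapolating ln τ over temperature gives 0.412 of the autumn–dusk step. If coupling partner has no effect on rate, τ = 6.79 min and target is 92.3%. If rate is first order in it, τ = 3.40 min and target is 97.2%. That span of 4.8 points is wider than the margin.

5. Your midpoint for eta is 94.7%, which leans to beta but leaves the call open.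

6. The forecast, whose numbers differ from yours, gives beta, eta 93% and beta 96.8%: “Beta is the likely winner, though the margin is modest.”

7. The flask gives neither: eta 95.9%, beta 96.1%.

    substrate + target → side product (k = 6.70 M⁻¹ min⁻¹, Ea = 62.0 kJ mol⁻¹)
    coupling partner + first chain carrier ⇌ target + second chain carrier (K = 0.380, k = 75000 M⁻¹ s⁻¹, Ea = 32.0 kJ mol⁻¹, ΔH = −33.0 kJ mol⁻¹)
    initiator → 2 initiating radical (k = 0.0410 min⁻¹, Ea = 94.0 kJ mol⁻¹)
    2 second chain carrier → ended chains (k = 4.00 × 10⁸ M⁻¹ s⁻¹, Ea = 11.0 kJ mol⁻¹)
    first chain carrier → ended carrier (k = 330 min⁻¹, Ea = 76.0 kJ mol⁻¹)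
    coupling partner → decomposition product (k = 1.10 × 10⁻⁴ min⁻¹, Ea = 93.0 kJ mol⁻¹)
    substrate + second chain carrier → released group + first chain carrier (k = 2.00 × 10⁶ M⁻¹ s⁻¹, Ea = 21.0 kJ mol⁻¹)
    substrate + initiating radical → capped initiator + first chain carrier (k = 3.70 × 10⁶ M⁻¹ s⁻¹, Ea = 10.0 kJ mol⁻¹)
    (constants at 25 °C)

Eta has 2.1% of its substrate left at 20 min, so the reckoning gives 95.4% against 95.9%. Beta, with 0% left, stands at a shortfall of 3.90%, above the 2.56% read earlier. The neighbouring flask is beta with 25 mM of substrate. It also ends with 0% left, so the same reckoning gives 97.4%, but it holds 82.4% target, a shortfall of 17.6%. Side product there stands at 16.7% of the charge.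

The data stem from a simulated flask with constants of no real substance; the scatter is artificial.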